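electrophile 11 mM; solid base 1.10 equiv; protic impurity 0.220 mM; time 5.0 h

- the equivalents of nucleophile at which the part of the electrophile that has reacted at 5.0 h is just 70%

- given per volume of solution although it is solid: solid base
- the amount of nucleophile is what is sought; it is there from the start
- at the start none of the solid base is in solution
- run time (flask): 5.0 h

    acid set free + free base ⇌ salt of the base (K1 = 12000 M⁻¹, k1 = 220 M⁻¹ h⁻¹)
    electrophile + protic impurity → quenched substrate (k2 = 510 M⁻¹ h⁻¹)
    electrophile + nucleophile → acid set free + target (k3 = 15 M⁻¹ h⁻¹)
    solid base ⇌ free base, rate k4*(cs4 - [free base]) while solid is left; crystals form when [free base] > cs4 (cs4 = 5.4 mM, k4 = 4.5 h⁻¹)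
    nucleophile + acid set free ⇌ protonated nucleophile, settled at all times (K5 = 27000 M⁻¹)
    electrophile + acid set free → side product (k6 = 19 M⁻¹ h⁻¹)

The neighbour to start from is a flask whose base catches each acid at once: a turnover there costs 1 free nucleophile, while a flask keeping its acid on nucleophile pays 2, and an even split of the acid pays 1.50.

In fractions of the electrophile charge, the impurity goes early, since its half-life against the charged electrophile, 0.124 h, is much shorter than the run. It takes 0.0200, so 0.980 enters the main step, 30.0% of the charge may remain, and the turnover is 0.680.

Taking free nucleophile at the logarithmic midpoint of the electrophile, the charge is 1.43 plus the cost per turnover times 0.438. The table of three rows reads: cost 1, 1.87 equiv; even split, 2.09 equiv; cost 2, 2.31 equiv.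

The row is picked by the base. Free base stands near 5.4 mM, as dissolving is faster than capture. With protonated and free nucleophile taken as equal, free acid stands at 0.0370 mM, so the base drains 0.0200 of the charge during the run. That gives the price 1.97, the free nucleophile lost per turnover, and a charge of 2.30 equiv.

The forecast stands above this reckoning at 2.35 equiv, on the ground that “each turnover effectively uses two nucleophiles”. The simulation gives 2.33 equiv.

At this charge the impurity's turnover was half done by 0.128 h, while the electrophile used, the impurity's take included, stood at 18.0% at 0.500 h and 52.0% at 2.50 h, with 57.2% of the nucleophile free at 2.50 h and 42.1% at 5.00 h. Those readings cost 1.98 free nucleophile per turnover against the price of 1.97, and the flask at twice the dilution, with 52.1% reacted, doubled drain and price 1.92, returns a charge of 2.30 equiv.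

The rate constants were chosen freely; what happens was integrated by code.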